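**Assumption:** the SMILES is taken literally (2S, 5S, 7S in benzofuran numbering O1, C2, C3, C3a, C4–C7, C7a, and S at the side-chain carbinol). This side-chain pairing is the one formed by SN2 (anti) opening of a cis, neryl-type 2,3-epoxide, so the C10 unit is taken from nerol, not geraniol.

## Retrosynthetic overview

1. Target ⇐ 4-O-prenyl enol ether of the C5-prenylated bicyclic dienone: a Claisen-then-Cope relay (O4 → C3a → C7) sets the acyl-bearing C7 centre last.
2. That dienone ⇐ aromatic 4-O-prenyl-2,3-dihydrobenzofuran: a palladium-catalysed enantioselective O-to-C prenyl shift sets C5.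
3. Dihydrofuran ring ⇐ acylphloroglucinol 4-O-prenyl ether + cis-epoxyneryl iodide: C-alkylation, then biomimetic 5-exo opening of the 2,3-epoxide by the ortho oxygen (sets C2, carries the carbinol centre).
4. Building blocks: 2,4,6-trihydroxytoluene, isobutyryl chloride, prenol; nerol (Sharpless epoxidation).
5. Ring order: the six-membered ring is the purchased phloroglucinol ring (dearomatised, never rebuilt); the dihydrofuran is the only ring closed (step 5).

## Route

Step 1
Reactants: 1 2-methylbenzene-1,3,5-triol (2,4,6-trihydroxytoluene); 2 2-methylpropanoyl chloride (isobutyryl chloride)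
Product: 3 2-methyl-1-(2,4,6-trihydroxy-3-methylphenyl)propan-1-one
Conditions: AlCl3 (3.5 equiv), PhNO2, 65 °C; then 1 M HCl
Reagents that add atoms: isobutyryl chloride 2, CC(C)C(Cl)=O
Why: Friedel–Crafts acylation of the strongly activated, symmetrical triol at either of its two equivalent free ring carbons gives one C-acyl ketone (no stereocentre is formed).

Step 2
Reactants: 3 2-methyl-1-(2,4,6-trihydroxy-3-methylphenyl)propan-1-one; 4 3-methylbut-2-en-1-ol (prenol)
Product: 5 1-{2,6-dihydroxy-3-methyl-4-[(3-methylbut-2-en-1-yl)oxy]phenyl}-2-methylpropan-1-one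
Conditions: 4 (1.1 equiv), PPh3, DIAD, THF, 0 °C → rt
Reagents that add atoms: prenol 4, CC(C)=CCO
Why: Mitsunobu etherification alkylates only the 4-hydroxyl, the most acidic one and the only one not hydrogen-bonded to the ketone, which blocks this oxygen for the later ring closure and stores the prenyl group destined for C5 (no stereocentre is formed).

Step 3
Reactants: 6 nerol, (2Z)-3,7-dimethylocta-2,6-dien-1-ol
Product: 7 [(2R,3S)-3-methyl-3-(4-methylpent-3-en-1-yl)oxiran-2-yl]methanol ((2R,3S)-2,3-epoxynerol)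
Conditions: Ti(OiPr)4 (10 mol%), D-(−)-diethyl tartrate (14 mol%), t-BuOOH (2 equiv, isooctane), 4 Å MS, CH2Cl2, −20 °C
Reagents that add atoms: tert-butyl hydroperoxide, CC(C)(C)OO
Why: Sharpless asymmetric epoxidation is specific for the allylic 2,3-alkene (the 6,7-alkene is untouched) and with D-(−)-diethyl tartrate delivers oxygen to the face of the Z-allylic alcohol that gives the (2R,3S) cis-epoxide in about 90–94% ee, which fixes both side-chain stereocentres.

Step 4
Reactants: 7 [(2R,3S)-3-methyl-3-(4-methylpent-3-en-1-yl)oxiran-2-yl]methanol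
Product: 8 (2S,3S)-2-(iodomethyl)-3-methyl-3-(4-methylpent-3-en-1-yl)oxirane
Conditions: I2, PPh3, imidazole, CH2Cl2, 0 °C, dark
Reagents that add atoms: iodine, [I][I]
Why: Appel-type iodination converts the primary alcohol into a soft primary iodide by SN2 at CH2 without opening the epoxide, so both stereocentres are kept (the C2 descriptor changes only because iodine outranks oxygen).

Step 5
Reactants: 5 1-{2,6-dihydroxy-3-methyl-4-[(3-methylbut-2-en-1-yl)oxy]phenyl}-2-methylpropan-1-one; 8 (2S,3S)-2-(iodomethyl)-3-methyl-3-(4-methylpent-3-en-1-yl)oxirane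
Product: 10 1-{(2S)-6-hydroxy-2-[(2S)-2-hydroxy-6-methylhept-5-en-2-yl]-5-methyl-4-[(3-methylbut-2-en-1-yl)oxy]-2,3-dihydro-1-benzofuran-7-yl}-2-methylpropan-1-one, via C-alkylated epoxide 9 (not isolated)
Conditions: KOH (2.2 equiv), MeOH/H2O (4:1), degassed, 0 → 40 °C, dark; then aq NH4Cl
Reagents that add atoms: none
Why: C-alkylation of a phenoxide in protic medium followed by a Baldwin-allowed 5-exo-tet epoxide opening: the dianion of 5, whose two oxygens are ketone-chelated and poor O-nucleophiles, attacks the iodide through its only free ring carbon, and the neighbouring 6-oxide (the 4-oxygen is blocked as the prenyl ether) then opens the epoxide by SN2 at the secondary carbon, which inverts that carbon to 2S and leaves the tertiary carbinol carbon S.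

Step 6
Reactants: 10 1-{(2S)-6-hydroxy-2-[(2S)-2-hydroxy-6-methylhept-5-en-2-yl]-5-methyl-4-[(3-methylbut-2-en-1-yl)oxy]-2,3-dihydro-1-benzofuran-7-yl}-2-methylpropan-1-one
Product: 11 (2S,5R)-6-hydroxy-2-[(2S)-2-hydroxy-6-methylhept-5-en-2-yl]-5-methyl-5-(3-methylbut-2-en-1-yl)-7-(2-methylpropanoyl)-2,3-dihydro-1-benzofuran-4(5H)-one
Conditions: Pd2(dba)3·CHCl3 (2.5 mol%), N,N'-(trans-cyclohexane-1,2-diyl)bis[2-(diphenylphosphanyl)benzamide] (7.5 mol%, enantiomer chosen for the 5R configuration of 11), toluene, 45 °C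
Reagents that add atoms: none
Why: Proposed new method: zerovalent palladium ionises the aryl prenyl ether (the acyl-stabilised 4-phenoxide is as good a leaving group as a nitrophenoxide), O-prenylation of the resulting ion pair is reversible whereas attack of C5, the ring carbon flanked by both oxygens, on the unsubstituted terminus of the π-prenyl ligand gives the stable vinylogous acid irreversibly, and the chiral bisphosphine pocket selects the face of C5 (catalyst control, ligand antipode confirmed in a two-run screen, the C5 epimer and the material from the minor epoxide enantiomer being diastereomers removed by chromatography); the closest known reactions are palladium-catalysed asymmetric allylic dearomatisation of naphthols and phenols, Trost-type asymmetric prenylation of oxindoles and palladium-catalysed C-allylation of phloroglucinol.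

Step 7
Reactants: 11 (2S,5R)-6-hydroxy-2-[(2S)-2-hydroxy-6-methylhept-5-en-2-yl]-5-methyl-5-(3-methylbut-2-en-1-yl)-7-(2-methylpropanoyl)-2,3-dihydro-1-benzofuran-4(5H)-one; 4 3-methylbut-2-en-1-ol (prenol)
Product: 12 (2S,5S)-2-[(2S)-2-hydroxy-6-methylhept-5-en-2-yl]-5-methyl-5-(3-methylbut-2-en-1-yl)-4-[(3-methylbut-2-en-1-yl)oxy]-7-(2-methylpropanoyl)-2,3-dihydro-1-benzofuran-6(5H)-one
Conditions: 4 (1.2 equiv), PPh3, DIAD, THF, 0 °C
Reagents that add atoms: prenol 4, CC(C)=CCO
Why: Mitsunobu O-alkylation of the vinylogous acid takes place at the free O4 terminus of the delocalised enolate, because O6 is held in the hydrogen-bonded chelate to the 7-acyl carbonyl, and gives the cross-conjugated prenyl enol ether without touching the tertiary alcohol (no stereocentre is formed; the C5 descriptor changes by priority only).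

Step 8
Reactants: 12 (2S,5S)-2-[(2S)-2-hydroxy-6-methylhept-5-en-2-yl]-5-methyl-5-(3-methylbut-2-en-1-yl)-4-[(3-methylbut-2-en-1-yl)oxy]-7-(2-methylpropanoyl)-2,3-dihydro-1-benzofuran-6(5H)-one
Product: 14 (2S,5S,7S)-2-[(2S)-2-hydroxy-6-methylhept-5-en-2-yl]-5-methyl-5,7-bis(3-methylbut-2-en-1-yl)-7-(2-methylpropanoyl)-2,3-dihydro-1-benzofuran-4,6(5H,7H)-dione, via 3a-(1,1-dimethylallyl) dienedione 13 (not isolated)
Conditions: tris(6,6,7,7,8,8,8-heptafluoro-2,2-dimethyloctane-3,5-dionato)europium, Eu(fod)3 (10 mol%), CHCl3, 60 °C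
Reagents that add atoms: none
Why: Proposed new method: a Claisen rearrangement can move the O4 prenyl group only to C3a (C5 is quaternary) and the strained 3a-(1,1-dimethylallyl) dienedione then undergoes Cope rearrangement through C3a–C7a=C7, which places a normal prenyl group on the acyl-bearing C7 and restores the vinylogous ester, the suprafacial relay running over the ring face opposite to both the C5 prenyl group and the C2 side chain so that C7 is formed as 7S with the two prenyl groups trans; the closest known reaction is the Eu(fod)3-catalysed para-Claisen–Cope rearrangement of aryl prenyl ethers.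

## Compound list

1 | 2-methylbenzene-1,3,5-triol (2,4,6-trihydroxytoluene) | Cc1c(O)cc(O)cc1O | starting material
2 | 2-methylpropanoyl chloride (isobutyryl chloride) | CC(C)C(Cl)=O | starting material
3 | 2-methyl-1-(2,4,6-trihydroxy-3-methylphenyl)propan-1-one | CC(C)C(=O)c1c(O)cc(O)c(C)c1O | intermediate
4 | 3-methylbut-2-en-1-ol (prenol) | CC(C)=CCO | starting material
5 | 1-{2,6-dihydroxy-3-methyl-4-[(3-methylbut-2-en-1-yl)oxy]phenyl}-2-methylpropan-1-one | CC(C)C(=O)c1c(O)cc(OCC=C(C)C)c(C)c1O | intermediate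
6 | nerol, (2Z)-3,7-dimethylocta-2,6-dien-1-ol | CC(C)=CCC/C(C)=C\CO | starting material
7 | [(2R,3S)-3-methyl-3-(4-methylpent-3-en-1-yl)oxiran-2-yl]methanol | OC[C@H]1O[C@@]1(C)CCC=C(C)C | intermediate
8 | (2S,3S)-2-(iodomethyl)-3-methyl-3-(4-methylpent-3-en-1-yl)oxirane | IC[C@H]1O[C@@]1(C)CCC=C(C)C | intermediate
9 | 1-{2,6-dihydroxy-3-methyl-4-[(3-methylbut-2-en-1-yl)oxy]-5-{[(2R,3S)-3-methyl-3-(4-methylpent-3-en-1-yl)oxiran-2-yl]methyl}phenyl}-2-methylpropan-1-one | CC(C)C(=O)c1c(O)c(C[C@H]2O[C@@]2(C)CCC=C(C)C)c(OCC=C(C)C)c(C)c1O | intermediate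
10 | 1-{(2S)-6-hydroxy-2-[(2S)-2-hydroxy-6-methylhept-5-en-2-yl]-5-methyl-4-[(3-methylbut-2-en-1-yl)oxy]-2,3-dihydro-1-benzofuran-7-yl}-2-methylpropan-1-one | CC(C)=CCC[C@](C)(O)[C@@H]1Cc2c(O1)c(C(=O)C(C)C)c(O)c(C)c2OCC=C(C)C | intermediate
11 | (2S,5R)-6-hydroxy-2-[(2S)-2-hydroxy-6-methylhept-5-en-2-yl]-5-methyl-5-(3-methylbut-2-en-1-yl)-7-(2-methylpropanoyl)-2,3-dihydro-1-benzofuran-4(5H)-one | CC(C)=CCC[C@](C)(O)[C@@H]1CC2=C(O1)C(C(=O)C(C)C)=C(O)[C@@](C)(CC=C(C)C)C2=O | intermediate
12 | (2S,5S)-2-[(2S)-2-hydroxy-6-methylhept-5-en-2-yl]-5-methyl-5-(3-methylbut-2-en-1-yl)-4-[(3-methylbut-2-en-1-yl)oxy]-7-(2-methylpropanoyl)-2,3-dihydro-1-benzofuran-6(5H)-one | CC(C)=CCC[C@](C)(O)[C@@H]1CC2=C(OCC=C(C)C)[C@](C)(CC=C(C)C)C(=O)C(C(=O)C(C)C)=C2O1 | intermediate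
13 | (2S,3aR,5S)-2-[(2S)-2-hydroxy-6-methylhept-5-en-2-yl]-5-methyl-5-(3-methylbut-2-en-1-yl)-3a-(2-methylbut-3-en-2-yl)-7-(2-methylpropanoyl)-3,3a-dihydro-1-benzofuran-4,6(2H,5H)-dione | CC(C)=CCC[C@](C)(O)[C@@H]1C[C@]2(C(C)(C)C=C)C(=O)[C@](C)(CC=C(C)C)C(=O)C(C(=O)C(C)C)=C2O1 | intermediate
14 | (2S,5S,7S)-2-[(2S)-2-hydroxy-6-methylhept-5-en-2-yl]-5-methyl-5,7-bis(3-methylbut-2-en-1-yl)-7-(2-methylpropanoyl)-2,3-dihydro-1-benzofuran-4,6(5H,7H)-dione (CNP0250451.1) | CC(C)=CCC[C@](C)(O)[C@@H]1CC2=C(O1)[C@@](CC=C(C)C)(C(=O)C(C)C)C(=O)[C@@](C)(CC=C(C)C)C2=O | target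

## Step count and risks

Total step count: 8. Longest linear sequence: 6 steps (1 → 3 → 5 → 10 → 11 → 12 → 14; the nerol arm 6 → 7 → 8 joins at step 5 and is also 6 steps to the target).

The three steps most likely to fail, each with a fallback:

First, step 5. The iodide 8 is a β-oxygenated primary halide, so its SN2 reaction at the ring carbon of the dianion of 5 may be slow and O-alkylation may compete. The fallback sets out from 3 (with 8) and comes back at 10. The unprotected triol 3, a much stronger carbon nucleophile, is alkylated with 8 (KOH, 3.2 equiv, MeOH/H2O) to give 2-methyl-1-(2,4,6-trihydroxy-3-methyl-5-{[(2R,3S)-3-methyl-3-(4-methylpent-3-en-1-yl)oxiran-2-yl]methyl}phenyl)propan-1-one F1, which is not isolated. It closes through either flanking oxygen to 1-{(2S)-4,6-dihydroxy-2-[(2S)-2-hydroxy-6-methylhept-5-en-2-yl]-5-methyl-2,3-dihydro-1-benzofuran-7-yl}-2-methylpropan-1-one F2 and its regioisomer 1-{(2S)-4,6-dihydroxy-2-[(2S)-2-hydroxy-6-methylhept-5-en-2-yl]-7-methyl-2,3-dihydro-1-benzofuran-5-yl}-2-methylpropan-1-one F3. F3 is removed by chromatography. Mitsunobu reaction of F2 with prenol 4 (PPh3, DIAD, THF) at its only non-chelated hydroxyl (on C4) then gives 10. The price is the loss of the regiocontrol that the prenyl ether provides.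

Second, step 6. The prenyl ether may ionise slowly, the ion pair may attack through C3a or C7, and the ligand may give poor facial control. The fallback sets out from 10 and comes back at 12, so step 7 is not needed. The sodium phenoxide of 10 (NaH, toluene, 0 °C) is alkylated with prenyl bromide as a contact ion pair, which directs the electrophile to the ortho carbon C5 (dearomatising ortho-C-alkylation of phenoxides in non-polar solvent). This gives 12 directly together with its C5 epimer (2S,5R)-2-[(2S)-2-hydroxy-6-methylhept-5-en-2-yl]-5-methyl-5-(3-methylbut-2-en-1-yl)-4-[(3-methylbut-2-en-1-yl)oxy]-7-(2-methylpropanoyl)-2,3-dihydro-1-benzofuran-6(5H)-one F4, which is separated by chromatography. Stereocontrol at C5 is given up for a diastereomer separation.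

Third, step 8. The Claisen step must join the substituted C3a to the dimethyl-bearing allyl terminus, the Lewis acid may instead cause an ion-pair shift to a 3a-prenyl isomer, and the facial preference may be modest. The fallback sets out from 10 and comes back at 14, reversing the order of the two prenyl transfers. Heating 10 (Eu(fod)3 in toluene at 100 °C, or PhNEt2 at 180 °C) starts the classical para-Claisen–Cope sequence of an aryl prenyl ether with both ortho positions blocked. The ortho-dienone (2S,5S)-6-hydroxy-2-[(2S)-2-hydroxy-6-methylhept-5-en-2-yl]-5-methyl-5-(2-methylbut-3-en-2-yl)-7-(2-methylpropanoyl)-2,3-dihydro-1-benzofuran-4(5H)-one F5 is not isolated. It rearranges to (2S,7S)-6-hydroxy-2-[(2S)-2-hydroxy-6-methylhept-5-en-2-yl]-5-methyl-7-(3-methylbut-2-en-1-yl)-7-(2-methylpropanoyl)-2,3-dihydro-1-benzofuran-4(7H)-one F6, formed together with its C7 epimer (2S,7R)-6-hydroxy-2-[(2S)-2-hydroxy-6-methylhept-5-en-2-yl]-5-methyl-7-(3-methylbut-2-en-1-yl)-7-(2-methylpropanoyl)-2,3-dihydro-1-benzofuran-4(7H)-one F7, which is separated. F6 is then prenylated at C5, now the only nucleophilic carbon (a 2-methyl-1,3-dione unit), with tert-butyl prenyl carbonate and the palladium catalyst of step 6, its ligand in whichever enantiomer leads to 5S here, to give 14. In this order the ligand must override any substrate bias at C5, and the C7 centre is no longer relayed from C5.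

## Further compounds

F1 | step 5 | 2-methyl-1-(2,4,6-trihydroxy-3-methyl-5-{[(2R,3S)-3-methyl-3-(4-methylpent-3-en-1-yl)oxiran-2-yl]methyl}phenyl)propan-1-one | CC(C)C(=O)c1c(O)c(C[C@H]2O[C@@]2(C)CCC=C(C)C)c(O)c(C)c1O
F2 | step 5 | 1-{(2S)-4,6-dihydroxy-2-[(2S)-2-hydroxy-6-methylhept-5-en-2-yl]-5-methyl-2,3-dihydro-1-benzofuran-7-yl}-2-methylpropan-1-one | CC(C)=CCC[C@](C)(O)[C@@H]1Cc2c(O1)c(C(=O)C(C)C)c(O)c(C)c2O
F3 | step 5 | 1-{(2S)-4,6-dihydroxy-2-[(2S)-2-hydroxy-6-methylhept-5-en-2-yl]-7-methyl-2,3-dihydro-1-benzofuran-5-yl}-2-methylpropan-1-one | CC(C)=CCC[C@](C)(O)[C@@H]1Cc2c(O1)c(C)c(O)c(C(=O)C(C)C)c2O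
F4 | step 6 | (2S,5R)-2-[(2S)-2-hydroxy-6-methylhept-5-en-2-yl]-5-methyl-5-(3-methylbut-2-en-1-yl)-4-[(3-methylbut-2-en-1-yl)oxy]-7-(2-methylpropanoyl)-2,3-dihydro-1-benzofuran-6(5H)-one | CC(C)=CCC[C@](C)(O)[C@@H]1CC2=C(OCC=C(C)C)[C@@](C)(CC=C(C)C)C(=O)C(C(=O)C(C)C)=C2O1
F5 | step 8 | (2S,5S)-6-hydroxy-2-[(2S)-2-hydroxy-6-methylhept-5-en-2-yl]-5-methyl-5-(2-methylbut-3-en-2-yl)-7-(2-methylpropanoyl)-2,3-dihydro-1-benzofuran-4(5H)-one | CC(C)=CCC[C@](C)(O)[C@@H]1CC2=C(O1)C(C(=O)C(C)C)=C(O)[C@](C)(C(C)(C)C=C)C2=O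
F6 | step 8 | (2S,7S)-6-hydroxy-2-[(2S)-2-hydroxy-6-methylhept-5-en-2-yl]-5-methyl-7-(3-methylbut-2-en-1-yl)-7-(2-methylpropanoyl)-2,3-dihydro-1-benzofuran-4(7H)-one | CC(C)=CCC[C@](C)(O)[C@@H]1CC2=C(O1)[C@@](CC=C(C)C)(C(=O)C(C)C)C(O)=C(C)C2=O
F7 | step 8 | (2S,7R)-6-hydroxy-2-[(2S)-2-hydroxy-6-methylhept-5-en-2-yl]-5-methyl-7-(3-methylbut-2-en-1-yl)-7-(2-methylpropanoyl)-2,3-dihydro-1-benzofuran-4(7H)-one | CC(C)=CCC[C@](C)(O)[C@@H]1CC2=C(O1)[C@](CC=C(C)C)(C(=O)C(C)C)C(O)=C(C)C2=O
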